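The earlier runs and the new flask are calculated from invented constants; scatter was added.

Commit to one clock and read the curve through it.

| setting | alder | flask |
|---|---|---|
| electrophile | 1.5 M | 1.5 M |
| nucleophile | 2 equiv | 2.00 equiv |
| scavenger | 0.15 equiv | 0.300 equiv |
| remark | run made earlier |  |
| time |  | 15 min |

alder run (percent of the electrophile charged)

| time / min | product / % | electrophile / % |
|---|---|---|
| 1.00 | 17.9 | 75.0 |
| 2.00 | 31.5 | 59.3 |
| 3.00 | 38.3 | 47.7 |
| 6.00 | 54.7 | 29.4 |
| 12.0 | 66.0 | 17.1 |

(standard deviation of a reading: 1 percentage point)

- what is said of acid set free includes idle adduct
- steps that have been proposed: electrophile + nucleophile -> acid set free + product; electrophile + acid set free <-> idle adduct; nucleophile + acid set free <-> protonated nucleophile; acid set free + scavenger -> scavenged by-product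
- no earlier run changes the charge of scavenger; that part of a forecast is a guess

- amount of product in percent of the electrophile charged, at 1.5 min, 5.0 min and 15 min

1. Define the product clock, the pseudo-first-order time of the first step: the electrophile present divided by the rate of making product. Mean electrophile and the product made over the first 1.00 min of the alder run read 4.89 min. As a slope on the electrophile present, this reading is 0.204 min⁻¹.

2. Take the clock to stretch in inverse proportion to [nucleophile], free form counted. Between 6.00 min and 12.0 min, the alder run reads 12.3 min. Free nucleophile there therefore reads 39.8% of its charge, a reading that carries the scatter of the points.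

3. Draw my curve from the alder run, leaving the added scavenger uncounted. At 1.5 min, the mean of the first two readings gives 24.7%. At 5.0 min, just past the first clock time, the bend is under way, and interpolation gives 49.2%. For 15 min, run the remaining electrophile on the stretched clock from the last reading, which gives 70.2%.

4. Fix the level. The electrophile is the limiting reagent: complete conversion leaves 0.300 equiv of nucleophile free by the balance, so the curve heads for 100%.

5. The forecast says 26%, 53% and 75%: “Doubling the scavenger should change little early on”. At the last point it stands higher than mine.

6. The flask gives 23.8%, 49.2% and 72.9%, within the forecast's tolerance.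

    electrophile + nucleophile → acid set free + product (k = 0.00120 L mol⁻¹ s⁻¹)
    electrophile + acid set free ⇌ idle adduct, settled at all times (K = 95.0 L mol⁻¹)
    nucleophile + acid set free ⇌ protonated nucleophile, settled at all times (K = 53.0 L mol⁻¹)
    acid set free + scavenger → scavenged by-product (k = 0.150 L mol⁻¹ s⁻¹)

In this flask, counting turnover up to 15 min, the product-making step is half done by 2.84 min, and the scavenger's step comes later, half done by 8.84 min; scavenger stands at 98.9% of its charge at 1.50 min and 45.4% at 15.0 min. Between 7.50 min and 15.0 min, the flask's product and electrophile read a clock of 10.4 min, while the alder clock stretched by the flask's mean free nucleophile gives 10.3 min.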